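**Strategy.** Ring A is read as a masked cyclobutene: C6 (on C5) and C20 (on quaternary C10) are cis one-carbon arms on the carbons β and α to the C1 ketone. One photochemical operation, an enone–acetylene [2+2] cycloaddition, forms C5–C6 and C10–C20, closes the four-membered ring and sets C5 and C10; ozonolysis later releases the two arms. The precursor is 4,4-dimethylcyclohex-2-enone carrying C9 as a silyloxymethyl group on its α-carbon. The lactone and ring C then come from a Knoevenagel/Diels–Alder pair, ring D from a vinyl-radical cyclisation.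

Key step: step 3

**Remarks on the chemistry (assumptions).**
- Atoms carry the ent-kaurane numbers of the target; α is the face of ring A bearing C20 and C6, β the face bearing C9.
- The C9 oxygen is carried as a TBDPS ether, because a more labile silyl ether would not survive the acid of step 5. Photoadduct 6 was checked against C5/C10 of the target; acetylene must enter on the α-face.
- Compounds 22–24 are C15 epimer mixtures; C15 is set in step 15.

Step 1
Reactants: 1 4,4-dimethylcyclohex-2-en-1-one; 2 formaldehyde
Product: 3 2-(hydroxymethyl)-4,4-dimethylcyclohex-2-en-1-one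
Conditions: 37% aq. HCHO, DMAP (0.3 equiv), THF–H2O, rt
Reagents that add atoms: none
Why: Morita–Baylis–Hillman reaction: DMAP adds reversibly to C5 of the enone and the resulting enolate is hydroxymethylated at C10 by formaldehyde before the catalyst is expelled, the gem-dimethyl group only slowing the addition.

Step 2
Reactants: 3 2-(hydroxymethyl)-4,4-dimethylcyclohex-2-en-1-one
Product: 4 2-[(tert-butyldiphenylsilyl)oxymethyl]-4,4-dimethylcyclohex-2-en-1-one
Conditions: TBDPSCl, imidazole, DMF, 0 °C → rt
Reagents that add atoms: tert-butyl(chloro)diphenylsilane, CC(C)(C)[Si](Cl)(c1ccccc1)c1ccccc1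
Why: Imidazole-promoted silylation of the primary allylic alcohol; the bulky, acid-stable and non-chelating TBDPS group is chosen to survive steps 3–7.

Step 3
Reactants: 4 2-[(tert-butyldiphenylsilyl)oxymethyl]-4,4-dimethylcyclohex-2-en-1-one; 5 acetylene
Product: 6 (1R,6R)-1-[(tert-butyldiphenylsilyl)oxymethyl]-5,5-dimethylbicyclo[4.2.0]oct-7-en-2-one
Conditions: hν (366 nm), acetylene-saturated CH2Cl2, AlBr3-activated chiral 1,3,2-oxazaborolidine (50 mol %), −75 °C
Reagents that add atoms: none
Why: Proposed new method: the chiral Lewis acid binds the C1 carbonyl of 4 and shifts its absorption to longer wavelength, so 366 nm light excites only the complex; its triplet adds to acetylene to give a 1,4-diradical, which after spin inversion collapses to the cyclobutene, forming C5–C6 and C10–C20 (closest known chemistry: enone–acetylene photocycloaddition to bicyclo[4.2.0]oct-7-en-2-ones, and oxazaborolidine–AlBr3-catalysed enantioselective enone–alkene [2+2] photocycloaddition, not yet run with acetylene or with an α-substituted 4,4-dialkyl enone). The one ring formed is the four-membered ring, closed by radical–radical recombination of the diradical (formal [2π+2π] cycloaddition, both bonds to the same face of the enone). C5 and C10 are set together: their cis relation is enforced by the four-membered ring, since a trans-fused bicyclo[4.2.0]octenone is too strained to persist, and their absolute sense depends on the catalyst shielding the β-face so that acetylene enters on the α-face (C10-Si, C5-Re), the catalyst antipode being chosen accordingly. Regiochemistry is no issue with the symmetrical alkyne, and quaternary C10 is created without an enolate, so the C9 oxygen cannot be lost by β-elimination. The selectivity needed is [2+2] addition over the lumiketone rearrangement of the 4,4-dialkyl enone and over secondary photolysis of the β,γ-unsaturated ketone product; a saturated acetylene solution at −75 °C and irradiation only where the complexed enone absorbs should secure it.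

Step 4
Reactants: 6 (1R,6R)-1-[(tert-butyldiphenylsilyl)oxymethyl]-5,5-dimethylbicyclo[4.2.0]oct-7-en-2-one
Product: 9 keto diol (C1 ketone; cis C20H2OH and C6H2OH; C9H2OTBDPS), via ozonide 7 (not isolated), via keto dialdehyde 8 (not isolated)
Conditions: O3, CH2Cl2, −78 °C; Me2S, −78 → 0 °C; NaBH4, EtOH–CH2Cl2, −78 °C
Reagents that add atoms: ozone, [O-][O+]=O
Why: Ozonolysis of the only C=C bond (strained cyclobutene) with reductive work-up, then chemoselective borohydride reduction of the two aldehydes at −78 °C beside the hindered C1 ketone, which is further masked once the C6 alkoxide closes to the hemiketal; no stereocentre is touched, so C6 and C20 stay cis.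

Step 5
Reactants: 9 keto diol
Product: 10 bridged methyl ketal with free C20 hydroxyl
Conditions: MeOH, PPTS (cat.), 3 Å MS, CH2Cl2, rt
Reagents that add atoms: methanol, CO
Why: Acid-catalysed mixed-ketal formation: only the C6 hydroxyl can reach C1 through a five-membered ring (a C20–O–C1 ring would be four-membered), which leaves the C20 hydroxyl as the single free alcohol; the configuration of the new ketal carbon is dictated by the α-face bridge and TBDPS tolerates PPTS.

Step 6
Reactants: 11 Meldrum's acid; 12 ethanethiol
Product: 13 3-(ethylsulfanyl)-3-oxopropanoic acid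
Conditions: MeCN, sealed tube, 80 °C
Reagents that add atoms: none
Why: Thermal acyl substitution on Meldrum's acid by the thiol with loss of acetone gives the malonic half thioester.

Step 7
Reactants: 10 bridged methyl ketal with free C20 hydroxyl; 13 3-(ethylsulfanyl)-3-oxopropanoic acid
Product: 14 C20 malonyl thioester (C20–O–CO–CH2–COSEt)
Conditions: DCC, DMAP (cat.), CH2Cl2, 0 °C → rt
Reagents that add atoms: none
Why: Steglich esterification of the only free hydroxyl (carbodiimide activation of the half thioester, probably through its ketene).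

Step 8
Reactants: 14 C20 malonyl thioester
Product: 15 C9 primary alcohol
Conditions: TBAF, AcOH, THF, 0 °C → rt
Reagents that add atoms: none
Why: Fluoride-induced desilylation, buffered with acetic acid so that the malonyl group does not migrate between the two oxygen arms on C10 and the thioester is not attacked.

Step 9
Reactants: 15 C9 primary alcohol
Product: 17 spiro lactone dienophile (C8=C9; thioester on C8), via C9 aldehyde 16 (not isolated)
Conditions: DMP, CH2Cl2, 0 °C → rt; then piperidine (cat.), 4 Å MS, rt
Reagents that add atoms: none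
Why: Dess–Martin oxidation gives the neopentyl C9 aldehyde, which undergoes intramolecular Knoevenagel condensation with the tethered malonyl methylene (piperidinium acetate formed in situ; six-membered ring) to the doubly activated C8=C9 lactone.

Step 10
Reactants: 17 spiro lactone dienophile; 18 buta-1,3-diene
Product: 19 Diels–Alder adduct (ring C: C8, C9, C11, C12=C13, C14)
Conditions: toluene, BHT (cat.), sealed tube, 100 °C
Reagents that add atoms: none
Why: Diels–Alder reaction of a doubly activated alkylidene 1,3-dicarbonyl dienophile: suprafacial addition makes C11 and C14 cis and so fixes C8 relative to C9, and the diene should enter from the lactone face turned towards C1 because in the ketal-locked chair C9 is axial and its other face is blocked by the syn-axial 4β-methyl group.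

Step 11
Reactants: 19 Diels–Alder adduct
Product: 20 C15 aldehyde
Conditions: Et3SiH, Lindlar Pd (cat.), acetone, rt
Reagents that add atoms: none
Why: Fukuyama reduction (Pd-catalysed hydrosilane reduction of a thioester) gives the aldehyde at C15 without touching the lactone, the poisoned catalyst sparing the ring C alkene.

Step 12
Reactants: 20 C15 aldehyde; 21 ethynylmagnesium bromide
Product: 22 propargylic alcohols (C15 epimers)
Conditions: THF, −78 °C; AcOH quench
Reagents that add atoms: none
Why: Grignard addition of the alkynyl nucleophile to the aldehyde, far faster than attack on the hindered lactone at −78 °C; C15 forms as an epimer mixture, which is harmless because C15 is reset in steps 14 and 15.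

Step 13
Reactants: 22 propargylic alcohols
Product: 24 allylic alcohols with ring D closed (16-methylene; C15 epimers), via vinylstannane 23 (not isolated)
Conditions: Bu3SnH, AIBN (cat.), PhH (0.02 M), 80 °C; then TsOH, MeOH–CH2Cl2, 0 °C → rt
Reagents that add atoms: none
Why: Tin-hydride-mediated radical enyne cyclisation: the stannyl radical adds to the terminal alkyne carbon C17, the C16 vinyl radical closes 5-exo-trig onto C13 and the C12 radical is reduced, C13 being fixed because the two-carbon bridge can only form on the face of ring C that carries C15; acid then protodestannylates C17 while methanol keeps the ketal intact.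

Step 14
Reactants: 24 allylic alcohols
Product: 25 16-methylene-15-ketone
Conditions: DMP, NaHCO3, CH2Cl2, 0 °C → rt
Reagents that add atoms: none
Why: Dess–Martin oxidation of the allylic alcohols converges both C15 epimers on one α-methylene ketone.

Step 15
Reactants: 25 16-methylene-15-ketone
Product: 26 (15R)-allylic alcohol (15-OH endo)
Conditions: NaBH4, CeCl3·7H2O, MeOH, −78 °C
Reagents that add atoms: none
Why: Luche 1,2-reduction: hydride should attack C15 from the open exo face (the side of C14 and the lactone carbonyl), since the endo face lies under the C9–C11–C12 bridge and its axial C11–H, which gives the endo (15R) alcohol of the target.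

Step 16
Reactants: 26 (15R)-allylic alcohol
Product: 27 15-acetate
Conditions: Ac2O, pyridine, DMAP (cat.), CH2Cl2, rt
Reagents that add atoms: acetic anhydride, CC(=O)OC(C)=O
Why: DMAP-catalysed acetylation of the secondary allylic alcohol.

Step 17
Reactants: 27 15-acetate
Product: 28 hydroxy ketone (C1=O, C6H2OH)
Conditions: 1 M aq. HCl, THF, rt
Reagents that add atoms: water, O
Why: Acid hydrolysis of the mixed ketal through the C1 oxocarbenium ion frees the C1 ketone and the C6 alcohol (in equilibrium with the hemiketal), dilute acid at room temperature leaving the allylic acetate and the lactone untouched.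

Step 18
Reactants: 28 hydroxy ketone
Product: 30 target CNP0108627.4, via saturated keto aldehyde 29 (not isolated)
Conditions: IBX, DMSO, rt → 70 °C
Reagents that add atoms: none
Why: IBX oxidises the primary C6 alcohol at room temperature and on warming dehydrogenates the C1 ketone (known one-pot alcohol oxidation–IBX dehydrogenation), which can enolise only towards C2 because C10 is quaternary, so only the C2=C3 enone forms; the aldehyde has no β-hydrogen and should keep its cis configuration at C5.

**Compound list**

1 | 4,4-dimethylcyclohex-2-en-1-one | CC1(C)CCC(=O)C=C1 | starting material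
2 | formaldehyde (37% aqueous) | C=O | starting material
3 | 2-(hydroxymethyl)-4,4-dimethylcyclohex-2-en-1-one | CC1(C)CCC(=O)C(CO)=C1 | intermediate
4 | 2-[(tert-butyldiphenylsilyl)oxymethyl]-4,4-dimethylcyclohex-2-en-1-one (C9 is the silyloxymethyl carbon) | CC1(C)CCC(=O)C(CO[Si](c2ccccc2)(c2ccccc2)C(C)(C)C)=C1 | intermediate
5 | acetylene | C#C | starting material
6 | (1R,6R)-1-[(tert-butyldiphenylsilyl)oxymethyl]-5,5-dimethylbicyclo[4.2.0]oct-7-en-2-one (cis-fused; cyclobutene on the α-face, C9H2OSi on the β-face of C10) | O=C1CCC(C)(C)[C@H]2C=C[C@@]12CO[Si](c1ccccc1)(c1ccccc1)C(C)(C)C | intermediate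
7 | ozonide of 6 (1,2,4-trioxolane spanning C6 and C20, cis-fused to ring A; the two acetal carbons are fixed by the bicycle) | O=C1CCC(C)(C)[C@H]2C3OOC(O3)[C@@]12CO[Si](c1ccccc1)(c1ccccc1)C(C)(C)C | intermediate (not isolated)
8 | 1-[(tert-butyldiphenylsilyl)oxymethyl]-3,3-dimethyl-6-oxocyclohexane-1,2-dicarbaldehyde, formyl groups (C20, C6) cis | O=C1CCC(C)(C)[C@@H](C=O)[C@]1(C=O)CO[Si](c1ccccc1)(c1ccccc1)C(C)(C)C | intermediate (not isolated)
9 | 2-[(tert-butyldiphenylsilyl)oxymethyl]-2,3-bis(hydroxymethyl)-4,4-dimethylcyclohexan-1-one, hydroxymethyl groups (C20, C6) cis on the α-face; equilibrates with its C1/C6 hemiketal | O=C1CCC(C)(C)[C@@H](CO)[C@]1(CO)CO[Si](c1ccccc1)(c1ccccc1)C(C)(C)C | intermediate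
10 | [8-[(tert-butyldiphenylsilyl)oxymethyl]-5-methoxy-2,2-dimethyl-6-oxabicyclo[3.2.1]octan-8-yl]methanol; O6–C7 is the C1–O–C6 bridge, the hydroxymethyl group (C20) is syn to that bridge, the silyloxymethyl group (C9) syn to the C2–C4 carbon bridge | CO[C@@]12CCC(C)(C)[C@@H](CO1)[C@]2(CO)CO[Si](c1ccccc1)(c1ccccc1)C(C)(C)C | intermediate
11 | Meldrum's acid (2,2-dimethyl-1,3-dioxane-4,6-dione) | CC1(C)OC(=O)CC(=O)O1 | starting material
12 | ethanethiol | CCS | starting material
13 | 3-(ethylsulfanyl)-3-oxopropanoic acid | CCSC(=O)CC(=O)O | intermediate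
14 | 10 acylated on the C20 oxygen: C20–O–CO–CH2–COSEt, C9H2OTBDPS retained | CO[C@@]12CCC(C)(C)[C@@H](CO1)[C@]2(COC(=O)CC(=O)SCC)CO[Si](c1ccccc1)(c1ccccc1)C(C)(C)C | intermediate
15 | as 14 with free C9H2OH | CO[C@@]12CCC(C)(C)[C@@H](CO1)[C@]2(COC(=O)CC(=O)SCC)CO | intermediate
16 | as 15 with C9 as aldehyde | CO[C@@]12CCC(C)(C)[C@@H](CO1)[C@]2(COC(=O)CC(=O)SCC)C=O | intermediate (not isolated)
17 | spiro lactone: S-ethyl 2-oxo-5,6-dihydro-2H-pyran-3-carbothioate whose C5 is spiro carbon C10 (C8 of the ketal core of 10); ring C10–C9=C8–C7(=O)–O–C20, C9 syn to the carbon bridge | CO[C@@]12CCC(C)(C)[C@@H](CO1)[C@@]23COC(=O)C(C(=O)SCC)=C3 | intermediate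
18 | buta-1,3-diene | C=CC=C | starting material
19 | Diels–Alder adduct: cyclohexene (C8, C9, C11, C12=C13, C14) cis-fused to the lactone; C11 and C14 on the lactone face turned towards C1, H9 and the C8 thioester (C15) on the face turned towards C5 | CO[C@@]12CCC(C)(C)[C@@H](CO1)[C@@]23COC(=O)[C@@]4(C(=O)SCC)CC=CC[C@@H]34 | intermediate
20 | as 19 with CHO (C15) in place of COSEt | CO[C@@]12CCC(C)(C)[C@@H](CO1)[C@@]23COC(=O)[C@@]4(C=O)CC=CC[C@@H]34 | intermediate
21 | ethynylmagnesium bromide (0.5 M in THF) | C#C[Mg]Br | starting material
22 | as 20 with CH(OH)C≡CH on C8 (C15 epimer mixture) | CO[C@@]12CCC(C)(C)[C@@H](CO1)[C@@]23COC(=O)[C@@]4(C(O)C#C)CC=CC[C@@H]34 | intermediate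
23 | vinylstannanes: ring D closed (C16–C13), C16=C17H–SnBu3, 15-OH (epimer mixture) | CO[C@@]12CCC(C)(C)[C@@H](CO1)[C@@]23COC(=O)[C@@]45C[C@@H](CC[C@@H]34)C(=C[Sn](CCCC)(CCCC)CCCC)C5O | intermediate (not isolated)
24 | allylic alcohols: bicyclo[3.2.1]octane with 16-methylene and 15-OH (C15 epimer mixture); C15–C16 bridge on the face of ring C opposite to C7 and C10 | CO[C@@]12CCC(C)(C)[C@@H](CO1)[C@@]23COC(=O)[C@@]45C[C@@H](CC[C@@H]34)C(=C)C5O | intermediate
25 | 16-methylene-15-ketone | CO[C@@]12CCC(C)(C)[C@@H](CO1)[C@@]23COC(=O)[C@@]45C[C@@H](CC[C@@H]34)C(=C)C5=O | intermediate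
26 | (15R)-alcohol, 15-OH endo (syn to the C9–C11–C12 bridge) | CO[C@@]12CCC(C)(C)[C@@H](CO1)[C@@]23COC(=O)[C@@]45C[C@@H](CC[C@@H]34)C(=C)[C@H]5O | intermediate
27 | 15-acetate of 26 | CO[C@@]12CCC(C)(C)[C@@H](CO1)[C@@]23COC(=O)[C@@]45C[C@@H](CC[C@@H]34)C(=C)[C@H]5OC(C)=O | intermediate
28 | hydroxy ketone: C1=O, C6H2OH on C5 (cis to C20), 15-OAc; equilibrates with its hemiketal | O=C1CCC(C)(C)[C@@H](CO)[C@@]12COC(=O)[C@@]34C[C@@H](CC[C@@H]23)C(=C)[C@H]4OC(C)=O | intermediate
29 | saturated keto aldehyde: C1=O, C6HO | O=C1CCC(C)(C)[C@@H](C=O)[C@@]12COC(=O)[C@@]34C[C@@H](CC[C@@H]23)C(=C)[C@H]4OC(C)=O | intermediate (not isolated)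
30 | target CNP0108627.4 (1-oxo-2-ene, 6-al, 7,20-lactone, 15-OAc, 16-ene) | O=C1C=CC(C)(C)[C@@H](C=O)[C@@]12COC(=O)[C@@]34C[C@@H](CC[C@@H]23)C(=C)[C@H]4OC(C)=O | target

**Step count.** Total: 18 steps. Longest linear sequence: 17 steps (1–5 and 7–18; step 6 prepares side component 13).

**Steps most likely to fail**

1. Step 3 (proposed new method). The chiral Lewis acid may bind weakly or unselectively to an enone that has no α-hydrogen, giving low enantioselectivity. Acetylene may also oligomerise or be hydrobrominated at the aluminium centre, and the product ketone may inhibit the catalyst. Fallback with known chemistry, from 4 and 5 back to 6: 4 and 5 are irradiated without the Lewis acid (Pyrex-filtered lamp, acetylene-saturated acetone, −78 °C) to give the racemic photoadduct F1. NaBH4 reduces the ketone to the racemic carbinol F2 (its carbinol configuration is immaterial). Esterification with (S)-O-methylmandelic acid (DCC, DMAP) and chromatographic separation of the diastereomers gives the mandelate F3 of the required enantiomer. K2CO3 in methanol releases the resolved carbinol F4, and Dess–Martin oxidation returns the route to 6.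

2. Step 10. Facial selectivity may be poor, with the diene entering on the C5 side, or the cycloaddition at neopentyl C9 may stall. Fallback, from 17 back to 19: aqueous acetic acid opens the ketal of 17 to the hydroxy ketone F5, and TBSCl/imidazole gives the silyl ether F6. In F6 ring A is no longer locked, C1 is a flat carbonyl and C5 carries the bulky CH2OTBS group, so butadiene (toluene, 100 °C) should add anti to C5 to give the adduct F7. CSA in methanol then removes the silyl group and re-forms the bridged methyl ketal, which is 19.

3. Step 15. Hydride may be delivered to the wrong face of C15, or conjugate reduction may compete. Fallback, from 22 back to 26: Dess–Martin oxidation of 22 gives the ynone F8. Noyori asymmetric transfer hydrogenation (Ru–TsDPEN catalyst of the antipode that gives the 15R carbinol, HCO2H/Et3N) sets C15 under reagent control and gives the propargylic alcohol F9. The tin-hydride cyclisation of step 13 gives the vinylstannane F10, and protodestannylation (TsOH, MeOH–CH2Cl2) gives 26 directly.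

**Further compounds**

F1 | step 3 | racemic cis-fused photoadduct | O=C1CCC(C)(C)C2C=CC12CO[Si](c1ccccc1)(c1ccccc1)C(C)(C)C
F2 | step 3 | racemic carbinol from F1 | OC1CCC(C)(C)C2C=CC12CO[Si](c1ccccc1)(c1ccccc1)C(C)(C)C
F3 | step 3 | (S)-O-methylmandelate of the carbinol with C5/C10 as in 6 | CO[C@@H](c1ccccc1)C(=O)OC1CCC(C)(C)[C@H]2C=C[C@@]12CO[Si](c1ccccc1)(c1ccccc1)C(C)(C)C
F4 | step 3 | resolved carbinol | OC1CCC(C)(C)[C@H]2C=C[C@@]12CO[Si](c1ccccc1)(c1ccccc1)C(C)(C)C
F5 | step 10 | hydroxy ketone form of the dienophile (C1=O, C6H2OH) | O=C1CCC(C)(C)[C@@H](CO)[C@@]12COC(=O)C(C(=O)SCC)=C2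
F6 | step 10 | C6 TBS ether of F5 | O=C1CCC(C)(C)[C@@H](CO[Si](C)(C)C(C)(C)C)[C@@]12COC(=O)C(C(=O)SCC)=C2
F7 | step 10 | Diels–Alder adduct of F6 | O=C1CCC(C)(C)[C@@H](CO[Si](C)(C)C(C)(C)C)[C@@]12COC(=O)[C@@]3(C(=O)SCC)CC=CC[C@@H]23
F8 | step 15 | ynone (C15=O, C16≡C17H) | CO[C@@]12CCC(C)(C)[C@@H](CO1)[C@@]23COC(=O)[C@@]4(C(=O)C#C)CC=CC[C@@H]34
F9 | step 15 | (15R)-propargylic alcohol | CO[C@@]12CCC(C)(C)[C@@H](CO1)[C@@]23COC(=O)[C@@]4([C@H](O)C#C)CC=CC[C@@H]34
F10 | step 15 | (15S)-vinylstannane with ring D closed | CO[C@@]12CCC(C)(C)[C@@H](CO1)[C@@]23COC(=O)[C@@]45C[C@@H](CC[C@@H]34)C(=C[Sn](CCCC)(CCCC)CCCC)[C@H]5O
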